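The plan cuts the two aryl C–O bonds at C2 and C6 of ring A (the benzene). This reduces the acylphloroglucinol to a 4-oxygenated isobutyrophenone. Once C3 and C5 carry the pyronylmethyl arms and C4 its oxygen, C2–H and C6–H are the only C–H bonds left on ring A. Both lie ortho to the C1 ketone, and pyrone rings B and C bear no ring hydrogen. One ketone-directed, palladium-catalysed operation converts both C–H bonds into C–O bonds. Its precursor 14 is 3,5-bis(pyronylmethyl)-4-hydroxyisobutyrophenone with all three hydroxyls capped as oxidation- and acid-proof methyl ethers, built by a double Mannich/quinone methide relay.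

Key step: step 6

Remark: the target has no stereocentre. The pyrones are drawn as their 4-hydroxy-2-pyrone tautomers. Silyl enol ether 2 is used as its E/Z mixture, since both isomers lead to the same pyrone.

Step 1
Reactants: 1 pentan-3-one
Product: 2 3-(trimethylsilyloxy)pent-2-ene (E/Z mixture)
Conditions: Me3SiCl, NaI, Et3N, MeCN, rt; pentane extraction, distillation
Reagents that add atoms: chlorotrimethylsilane, C[Si](C)(C)Cl
Why: Silyl enol ether formation by soft enolisation: iodotrimethylsilane generated in the flask silylates the carbonyl oxygen, triethylamine removes an α-proton, and the symmetry of 1 allows only one constitutional isomer.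

Step 2
Reactants: 2 3-(trimethylsilyloxy)pent-2-ene; 3 malonyl dichloride
Product: 5 6-ethyl-4-hydroxy-5-methyl-2H-pyran-2-one, via 4-methyl-3,5-dioxoheptanoyl chloride 4 (not isolated)
Conditions: 3 (1.0 equiv), Et2O, −78 °C to rt
Reagents that add atoms: none
Why: Acylative [3+3] cyclocondensation of a silyl enol ether with malonyl dichloride: C-acylation at the nucleophilic alkene carbon gives 4, whose enolised ethyl ketone oxygen closes onto the second acid chloride to a six-membered lactone that tautomerises to the 4-hydroxy-2-pyrone, and the preformed enol ether lets this run cold, ahead of the self-condensation of 3 that troubles free ketones.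

Step 3
Reactants: 6 1-(4-hydroxyphenyl)-2-methylpropan-1-one (4'-hydroxyisobutyrophenone); 7 formaldehyde
Product: 9 1-[3,5-bis((dimethylamino)methyl)-4-hydroxyphenyl]-2-methylpropan-1-one, via mono-Mannich base 8 (not isolated)
Conditions: 37% aq. HCHO (3 equiv), 40% aq. Me2NH (3 equiv), EtOH, reflux
Reagents that add atoms: dimethylamine, CNC
Why: Twofold phenolic Mannich reaction: in the amine-basic medium the phenoxide ring attacks the iminium species at both free ortho positions (the para position is blocked by the acyl group), while the hindered, poorly enolised isobutyryl α-carbon stays untouched.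

Step 4
Reactants: 9 1-[3,5-bis((dimethylamino)methyl)-4-hydroxyphenyl]-2-methylpropan-1-one; 5 6-ethyl-4-hydroxy-5-methyl-2H-pyran-2-one
Product: 13 1-[4-hydroxy-3,5-bis[(6-ethyl-4-hydroxy-5-methyl-2-oxo-2H-pyran-3-yl)methyl]phenyl]-2-methylpropan-1-one, via first ortho-quinone methide 10 (not isolated), via mono-pyronylmethyl Mannich base 11 (not isolated), via second ortho-quinone methide 12 (not isolated)
Conditions: 5 (2.2 equiv), 1,4-dioxane, reflux, N2 sweep
Reagents that add atoms: none
Why: Amine-exchange alkylation through ortho-quinone methides: the acidic pyrone protonates a benzylic amine, heat expels volatile dimethylamine, and C3 of 5, its only nucleophilic carbon, adds in a Michael sense with rearomatisation, the sequence then repeating at the second arm.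

Step 5
Reactants: 13 1-[4-hydroxy-3,5-bis[(6-ethyl-4-hydroxy-5-methyl-2-oxo-2H-pyran-3-yl)methyl]phenyl]-2-methylpropan-1-one
Product: 14 1-[3,5-bis[(6-ethyl-4-methoxy-5-methyl-2-oxo-2H-pyran-3-yl)methyl]-4-methoxyphenyl]-2-methylpropan-1-one
Conditions: Me2SO4 (4 equiv), K2CO3 (5 equiv), acetone, reflux
Reagents that add atoms: dimethyl sulfate, COS(=O)(=O)OC
Why: Williamson-type O-methylation: the hard electrophile dimethyl sulfate with K2CO3 alkylates the phenoxide and the C4 oxygen of the 3-substituted 4-hydroxy-2-pyrones in preference to C3 or the lactone carbonyl oxygen, and methyl is chosen because it withstands warm CF3CO2H and trivalent iodine and adds no new arene C–H bond.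

Step 6
Reactants: 14 1-[3,5-bis[(6-ethyl-4-methoxy-5-methyl-2-oxo-2H-pyran-3-yl)methyl]-4-methoxyphenyl]-2-methylpropan-1-one
Product: 17 1-[3,5-bis[(6-ethyl-4-methoxy-5-methyl-2-oxo-2H-pyran-3-yl)methyl]-2,6-dihydroxy-4-methoxyphenyl]-2-methylpropan-1-one, via mono(trifluoroacetate) 15 (not isolated), via bis(trifluoroacetate) 16 (not isolated)
Conditions: Pd(OAc)2 (10 mol %), PhI(OCOCF3)2 (3 equiv, two portions), CF3CO2H/(CF3CO)2O 9:1, 25 to 60 °C; then aq. NaHCO3/THF, rt
Reagents that add atoms: [bis(trifluoroacetoxy)iodo]benzene, O=C(OI(OC(=O)C(F)(F)F)c1ccccc1)C(F)(F)F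
Why: In CF3CO2H, Pd(OAc)2 becomes electrophilic Pd(OCOCF3)2, which binds the isobutyryl oxygen and cleaves the C2–H bond by concerted metalation–deprotonation to a five-membered palladacycle; PhI(OCOCF3)2 raises it to tetravalent palladium, and C–O reductive elimination releases aryl trifluoroacetate 15. Because the anhydride keeps 15 esterified, no hydrogen-bonded or chelating ortho-phenol arises, the carbonyl can turn to the other side, and the same cycle at C6–H gives 16, whose two labile esters are hydrolysed in the bicarbonate work-up. The closest known reaction type is the palladium- or ruthenium-catalysed ketone-directed ortho C–H hydroxylation of aryl alkyl ketones with trivalent iodine oxidants in CF3CO2H/(CF3CO)2O, run here twice on one ring. No ring is closed and no stereocentre is created. The selectivity needed is arene C–H against the two bridging CH2 groups, the isopropyl methine and the pyrone alkyl groups; it is secured by chelation (only C2 and C6 fit a five-membered metallacycle), by the absence of any other sp2 C–H bond in 14, and by the acidic medium, in which hydrogen-bonded or protonated 4-methoxypyrones and methyl-capped oxygens are poor partners for the oxidant. The main burden is steric, since each C–H is flanked by the acyl group and a pyronylmethyl arm, which is why the small Pd(OCOCF3)2 is preferred to the bulkier [RuCl2(p-cymene)]2.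

Step 7
Reactants: 17 1-[3,5-bis[(6-ethyl-4-methoxy-5-methyl-2-oxo-2H-pyran-3-yl)methyl]-2,6-dihydroxy-4-methoxyphenyl]-2-methylpropan-1-one
Product: 18 1-[3,5-bis[(6-ethyl-4-hydroxy-5-methyl-2-oxo-2H-pyran-3-yl)methyl]-2,4,6-trihydroxyphenyl]-2-methylpropan-1-one (target)
Conditions: BBr3 (10 equiv), CH2Cl2, −78 °C to rt; then H2O, 0 °C
Reagents that add atoms: none
Why: Lewis-acid ether cleavage: BBr3 binds the twisted, doubly ortho-substituted aryl ether oxygen and the pyrone carbonyl oxygens (turning each 4-methoxy group into a methoxypyrylium-like methyl donor), bromide removes the three methyl groups by SN2 attack, and hydrolysis of the borates frees the target, while ketone, lactones and methylene bridges should hold at or below room temperature.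

Compound list
1 | pentan-3-one | CCC(=O)CC | starting material
2 | 3-(trimethylsilyloxy)pent-2-ene (E/Z mixture) | CC=C(CC)O[Si](C)(C)C | intermediate
3 | malonyl dichloride | O=C(Cl)CC(=O)Cl | starting material
4 | 4-methyl-3,5-dioxoheptanoyl chloride (not isolated) | CCC(=O)C(C)C(=O)CC(=O)Cl | intermediate
5 | 6-ethyl-4-hydroxy-5-methyl-2H-pyran-2-one | CCc1oc(=O)cc(O)c1C | intermediate
6 | 1-(4-hydroxyphenyl)-2-methylpropan-1-one | CC(C)C(=O)c1ccc(O)cc1 | starting material
7 | formaldehyde | C=O | starting material
8 | 1-[3-((dimethylamino)methyl)-4-hydroxyphenyl]-2-methylpropan-1-one (not isolated) | CC(C)C(=O)c1ccc(O)c(CN(C)C)c1 | intermediate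
9 | 1-[3,5-bis((dimethylamino)methyl)-4-hydroxyphenyl]-2-methylpropan-1-one | CC(C)C(=O)c1cc(CN(C)C)c(O)c(CN(C)C)c1 | intermediate
10 | 2-((dimethylamino)methyl)-6-methylidene-4-(2-methylpropanoyl)cyclohexa-2,4-dien-1-one (not isolated) | C=C1C=C(C(=O)C(C)C)C=C(CN(C)C)C1=O | intermediate
11 | 1-[3-((dimethylamino)methyl)-5-[(6-ethyl-4-hydroxy-5-methyl-2-oxo-2H-pyran-3-yl)methyl]-4-hydroxyphenyl]-2-methylpropan-1-one (not isolated) | CC(C)C(=O)c1cc(CN(C)C)c(O)c(Cc2c(O)c(C)c(CC)oc2=O)c1 | intermediate
12 | 2-[(6-ethyl-4-hydroxy-5-methyl-2-oxo-2H-pyran-3-yl)methyl]-6-methylidene-4-(2-methylpropanoyl)cyclohexa-2,4-dien-1-one (not isolated) | C=C1C=C(C(=O)C(C)C)C=C(Cc2c(O)c(C)c(CC)oc2=O)C1=O | intermediate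
13 | 1-[4-hydroxy-3,5-bis[(6-ethyl-4-hydroxy-5-methyl-2-oxo-2H-pyran-3-yl)methyl]phenyl]-2-methylpropan-1-one | CC(C)C(=O)c1cc(Cc2c(O)c(C)c(CC)oc2=O)c(O)c(Cc2c(O)c(C)c(CC)oc2=O)c1 | intermediate
14 | 1-[3,5-bis[(6-ethyl-4-methoxy-5-methyl-2-oxo-2H-pyran-3-yl)methyl]-4-methoxyphenyl]-2-methylpropan-1-one | CC(C)C(=O)c1cc(Cc2c(OC)c(C)c(CC)oc2=O)c(OC)c(Cc2c(OC)c(C)c(CC)oc2=O)c1 | intermediate
15 | 2-trifluoroacetoxy derivative of 14 (not isolated) | CC(C)C(=O)c1cc(Cc2c(OC)c(C)c(CC)oc2=O)c(OC)c(Cc2c(OC)c(C)c(CC)oc2=O)c1OC(=O)C(F)(F)F | intermediate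
16 | 2,6-bis(trifluoroacetoxy) derivative of 14 (not isolated) | CC(C)C(=O)c1c(OC(=O)C(F)(F)F)c(Cc2c(OC)c(C)c(CC)oc2=O)c(OC)c(Cc2c(OC)c(C)c(CC)oc2=O)c1OC(=O)C(F)(F)F | intermediate
17 | 1-[3,5-bis[(6-ethyl-4-methoxy-5-methyl-2-oxo-2H-pyran-3-yl)methyl]-2,6-dihydroxy-4-methoxyphenyl]-2-methylpropan-1-one | CC(C)C(=O)c1c(O)c(Cc2c(OC)c(C)c(CC)oc2=O)c(OC)c(Cc2c(OC)c(C)c(CC)oc2=O)c1O | intermediate
18 | 1-[3,5-bis[(6-ethyl-4-hydroxy-5-methyl-2-oxo-2H-pyran-3-yl)methyl]-2,4,6-trihydroxyphenyl]-2-methylpropan-1-one | CCc1oc(=O)c(Cc2c(O)c(Cc3c(O)c(C)c(CC)oc3=O)c(O)c(C(=O)C(C)C)c2O)c(O)c1C | target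

Total step count: 7.
Longest linear sequence: 6 (steps 1, 2, 4, 5, 6, 7). Step 3 is a one-step side branch.

Steps most likely to fail

**Step 6.**
- Metalation may be slow because each C–H bond is flanked on both sides.
- The reaction may stall after the first oxygenation, since the ketone must lie near-coplanar next to an ortho ester to direct the second event.
- Oxidation at the bridging CH2 groups or α to the ketone may compete.
- The fallback gives up C–H oxygenation and buys the three ring oxygens. It sets out from pyrone 5 and comes back at target 18.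
- Commercial 2-methyl-1-(2,4,6-trihydroxyphenyl)propan-1-one F1 is aminomethylated twice with formaldehyde 7 and dimethylamine (EtOH, 0 °C to rt). This gives 1-[3,5-bis((dimethylamino)methyl)-2,4,6-trihydroxyphenyl]-2-methylpropan-1-one F2.
- F2 is then heated with 5 (2.2 equiv) in dioxane. Both arms exchange amine for C3 of the pyrone through quinone methides, the classical way to methylene-bridged acylphloroglucinols.

**Step 7.**
- Removal of the vinylogous-ester methyl groups on rings B and C may be incomplete.
- Forcing may bring acid-induced migration or loss of the methylene bridges, or cyclodehydration between a phenol and a pyrone hydroxyl.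
- The fallback changes the protecting-group plan to acyl caps that leave under mild base. It sets out from triol 13 and comes back at target 18.
- Ac2O/pyridine converts 13 into its tri-O-acetate F3.
- The twofold ketone-directed oxygenation is run without acid solvent: Pd(OCOCF3)2, PhI(OCOCF3)2, a few equivalents of (CF3CO)2O, 1,2-dichloroethane, 80 °C. It gives the 2,6-bis(trifluoroacetoxy) triacetate F4.
- F4 is taken crude into K2CO3/MeOH at 0 °C, where all five esters are methanolysed.

**Step 4.**
- Loss of amine from the electron-poor phenol may be sluggish.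
- The exchange may stop after one arm.
- The quinone methides may self-condense during prolonged heating.
- The fallback replaces thermal, reversible amine extrusion by irreversible, base-triggered elimination from a quaternary salt at ambient temperature. It sets out from Mannich base 9 and comes back at triol 13.
- Excess MeI in acetone (no base, so the phenol stays free) precipitates [2-hydroxy-5-(2-methylpropanoyl)-1,3-phenylene]bis(methylene)bis(trimethylammonium) diiodide F5.
- F5 is stirred with 5 (2.2 equiv) and K2CO3 in MeCN/H2O at rt to 40 °C. The phenoxide expels the neutral amine, and the pyrone enolate captures each quinone methide at C3.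

Further compounds
F1 | step 6 | 2-methyl-1-(2,4,6-trihydroxyphenyl)propan-1-one | CC(C)C(=O)c1c(O)cc(O)cc1O
F2 | step 6 | 1-[3,5-bis((dimethylamino)methyl)-2,4,6-trihydroxyphenyl]-2-methylpropan-1-one | CC(C)C(=O)c1c(O)c(CN(C)C)c(O)c(CN(C)C)c1O
F3 | step 7 | tri-O-acetate of 13 | CC(C)C(=O)c1cc(Cc2c(OC(C)=O)c(C)c(CC)oc2=O)c(OC(C)=O)c(Cc2c(OC(C)=O)c(C)c(CC)oc2=O)c1
F4 | step 7 | 2,6-bis(trifluoroacetoxy) derivative of F3 | CC(C)C(=O)c1c(OC(=O)C(F)(F)F)c(Cc2c(OC(C)=O)c(C)c(CC)oc2=O)c(OC(C)=O)c(Cc2c(OC(C)=O)c(C)c(CC)oc2=O)c1OC(=O)C(F)(F)F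
F5 | step 4 | [2-hydroxy-5-(2-methylpropanoyl)-1,3-phenylene]bis(methylene)bis(trimethylammonium) diiodide | CC(C)C(=O)c1cc(C[N+](C)(C)C)c(O)c(C[N+](C)(C)C)c1.[I-].[I-]
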